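**Retrosynthetic overview**

- The strategy rests on two features: in rings A and B, C4 (equatorial methyl, axial carboxyl C19), the trans fusion C5/C10, the equatorial C9 chain and the C8=C17 methylene are the imprint of an (E,E)-diene folded chair–chair from a 2-methyl-3-oxo ester head, and in the side chain C13 with its methyl and hydroxyl is C3 of (R)-linalool.
- Endgame: the C15 and C19 acids come from a 13,15,19-triol, which comes from LiAlH4 cleavage of the auxiliary ester and two acetates after removal of the C3 oxygen; C15 is carried as its acetate because C19 has to be reduced and reoxidised anyway.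
- Key disconnection: C4–C5 and C9–C10 by oxidative radical bicyclisation of an 8-phenylmenthyl 2-methyl-3-oxo ester; ring A closes first, then ring B, in the same step, and termination gives C8=C17.
- Precursor: C3–C4 by homologation of a C3 aldehyde with the auxiliary 2-diazopropanoate; the aldehyde comes from a terminal epoxide that is installed on the geranyl unit before coupling.
- Chain: C6–C7 by alkylation of 6,7-epoxygeranyl phenyl sulfone with the (E)-allylic bromide made from (R)-linalool, then desulfonylation and hydroboration of the vinyl group (C14, C15).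

Key step: step 13

Assumption: in the C4 radical the ester carbonyl of the (−)-8-phenylmenthyl group lies syn to the C3 ketone carbon and the bulky alkoxy group points to the C4 methyl side, so that the phenyl ring covers the face that would lead to the antipodal bicycle; (R)-(−)-linalool of high enantiomeric purity is assumed to be available.

Remark: labdane numbering is used for the carbons of 18 and later compounds (C19 ester carbon, C4 its α-carbon, C3 ketone, C10=C5 and C8=C9 the two alkenes, C13 the carbinol carbon).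

**Route**

Step 1
Reactants: 1 (R)-(−)-linalool
Product: 2 (2E,6R)-2,6-dimethylocta-2,7-diene-1,6-diol
Conditions: SeO2 (cat.), t-BuOOH, salicylic acid (cat.), CH2Cl2, rt
Reagents that add atoms: selenium dioxide, O=[Se]=O; tert-butyl hydroperoxide, CC(C)(C)OO
Why: Riley allylic oxidation (ene reaction, then [2,3]-sigmatropic shift) attacks the electron-rich trisubstituted alkene and hydroxylates its (E)-methyl group, while the vinyl group and the tertiary carbinol centre are not touched.

Step 2
Reactants: 2 (2E,6R)-2,6-dimethylocta-2,7-diene-1,6-diol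
Product: 3 (3R,6E)-8-bromo-3,7-dimethylocta-1,6-dien-3-ol
Conditions: CBr4, PPh3, CH2Cl2, −20 °C
Reagents that add atoms: carbon tetrabromide, BrC(Br)(Br)Br
Why: Appel bromination displaces the primary allylic oxyphosphonium group by SN2 at low temperature, where the hindered tertiary alcohol does not react and the (E)-alkene is kept.

Step 3
Reactants: 4 geranyl bromide
Product: 5 geranyl phenyl sulfone
Conditions: PhSO2Na, DMF, rt
Reagents that add atoms: sodium benzenesulfinate, [Na+].[O-]S(=O)c1ccccc1
Why: SN2 S-alkylation of the sulfinate by the primary allylic bromide gives the allylic sulfone with the (E)-alkene unchanged.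

Step 4
Reactants: 5 geranyl phenyl sulfone
Product: 6 6,7-epoxygeranyl phenyl sulfone (racemic at the epoxide)
Conditions: mCPBA, NaHCO3, CH2Cl2, 0 °C
Reagents that add atoms: 3-chloroperoxybenzoic acid, OOC(=O)c1cccc(Cl)c1
Why: Prilezhaev epoxidation takes the electron-rich 6,7-alkene in preference to the 2,3-alkene, which is deactivated by the allylic sulfonyl group, and the configuration of the epoxide is irrelevant because it is destroyed in step 9.

Step 5
Reactants: 3 (3R,6E)-8-bromo-3,7-dimethylocta-1,6-dien-3-ol; 6 6,7-epoxygeranyl phenyl sulfone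
Product: 8 (3R,6E,10E)-14,15-epoxy-3,7,11,15-tetramethyl-9-(phenylsulfonyl)hexadeca-1,6,10-trien-3-ol (mixture at C9 and C14), via α-lithio sulfone 7 (not isolated)
Conditions: 6 (2.2 equiv), n-BuLi (2.1 equiv), THF, −78 °C; then 3, −78 → −40 °C
Reagents that add atoms: none
Why: Sulfone-anion alkylation (Julia-type allyl sulfone coupling) joins the α-carbon of the sulfonyl carbanion to the primary allylic bromide by SN2, so the C6–C7 bond forms without allylic transposition and both (E)-alkenes are kept, the second equivalent of anion covering the free tertiary hydroxyl.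

Step 6
Reactants: 8 (3R,6E,10E)-14,15-epoxy-3,7,11,15-tetramethyl-9-(phenylsulfonyl)hexadeca-1,6,10-trien-3-ol
Product: 9 (3R,6E,10E)-14,15-epoxy-3,7,11,15-tetramethylhexadeca-1,6,10-trien-3-ol (C14 epimers)
Conditions: PdCl2(dppp) (cat., dppp = 1,3-bis(diphenylphosphino)propane), LiBHEt3, THF, 0 °C
Reagents that add atoms: none
Why: Reductive desulfonylation of the allylic sulfone through a π-allyl complex of zerovalent palladium delivers hydride to the less substituted allyl terminus, which keeps the trisubstituted (E)-alkene in place, and the trisubstituted epoxide is expected to be opened more slowly than the catalytic cycle turns over.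

Step 7
Reactants: 9 (3R,6E,10E)-14,15-epoxy-3,7,11,15-tetramethylhexadeca-1,6,10-trien-3-ol
Product: 11 (3R,6E,10E)-14,15-epoxy-3,7,11,15-tetramethylhexadeca-6,10-diene-1,3-diol, via B-alkyl-9-BBN adduct 10 (not isolated)
Conditions: 9-BBN (2.5 equiv), THF, 0 °C → rt; then NaOH, H2O2, 0 °C
Reagents that add atoms: hydrogen peroxide, OO
Why: Hydroboration–oxidation with bulky 9-BBN selects the monosubstituted vinyl group over the trisubstituted alkenes and places boron on the terminal carbon, and alkaline peroxide oxidises the C–B bond without opening the epoxide or touching the carbinol centre.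

Step 8
Reactants: 11 (3R,6E,10E)-14,15-epoxy-3,7,11,15-tetramethylhexadeca-6,10-diene-1,3-diol
Product: 12 (3R,6E,10E)-14,15-epoxy-3,7,11,15-tetramethylhexadeca-6,10-diene-1,3-diyl diacetate
Conditions: Ac2O, Et3N, DMAP, CH2Cl2, rt → 40 °C
Reagents that add atoms: acetic anhydride, CC(=O)OC(C)=O
Why: DMAP-catalysed acylation acetylates the primary alcohol quickly and the unhindered tertiary alcohol on longer reaction, giving the two acetate spectators for the radical step under basic conditions that leave the epoxide intact.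

Step 9
Reactants: 12 (3R,6E,10E)-14,15-epoxy-3,7,11,15-tetramethylhexadeca-6,10-diene-1,3-diyl diacetate
Product: 13 (3R,6E,10E)-3,7,11-trimethyl-14-oxotetradeca-6,10-diene-1,3-diyl diacetate
Conditions: H5IO6, THF–H2O, 0 °C
Reagents that add atoms: none
Why: Periodic acid hydrolyses the trisubstituted epoxide at its tertiary carbon and cleaves the resulting glycol (Malaprade fission) to the C3 aldehyde and acetone, while the internal alkenes and both acetates are inert.

Step 10
Reactants: 14 (−)-8-phenylmenthol; 15 ethyl 2-methyl-3-oxobutanoate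
Product: 16 (−)-8-phenylmenthyl 2-methyl-3-oxobutanoate (C2 epimers)
Conditions: DMAP (cat.), toluene, reflux, removal of EtOH
Reagents that add atoms: none
Why: DMAP-catalysed transesterification of an enolisable β-keto ester proceeds through the acylketene and is driven by loss of ethanol, so the hindered secondary alcohol is acylated without an activated acid derivative.

Step 11
Reactants: 16 (−)-8-phenylmenthyl 2-methyl-3-oxobutanoate
Product: 17 (−)-8-phenylmenthyl 2-diazopropanoate
Conditions: 4-acetamidobenzenesulfonyl azide, DBU, MeCN, 0 °C → rt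
Reagents that add atoms: 4-acetamidobenzenesulfonyl azide, CC(=O)Nc1ccc(cc1)S(=O)(=O)N=[N+]=[N-]
Why: Regitz deacylative diazo transfer: the enolate attacks the sulfonyl azide and the triazene fragments with transfer of the acetyl group to the sulfonamide nitrogen, which leaves the 2-diazopropanoate.

Step 12
Reactants: 13 (3R,6E,10E)-3,7,11-trimethyl-14-oxotetradeca-6,10-diene-1,3-diyl diacetate; 17 (−)-8-phenylmenthyl 2-diazopropanoate
Product: 18 (−)-8-phenylmenthyl (6E,10E,14R)-14,16-diacetoxy-2,6,10,14-tetramethyl-3-oxohexadeca-6,10-dienoate (C2 epimers)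
Conditions: BF3·OEt2 (cat.), CH2Cl2, −78 °C
Reagents that add atoms: none
Why: Roskamp homologation: the diazo carbon adds to the Lewis-acid-activated aldehyde and 1,2-hydride shift with loss of N2 gives the 2-methyl-3-oxo ester, whose C4 epimers are equivalent because C4 becomes the radical centre.

Step 13
Reactants: 18 (−)-8-phenylmenthyl (6E,10E,14R)-14,16-diacetoxy-2,6,10,14-tetramethyl-3-oxohexadeca-6,10-dienoate
Product: 19 (−)-8-phenylmenthyl (13R)-13,15-diacetoxy-3-oxolabd-8(17)-en-19-oate
Conditions: Mn(OAc)3·2H2O (2.2 equiv), Cu(OAc)2·H2O (1 equiv), degassed AcOH, rt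
Reagents that add atoms: none
Why: Mn(OAc)3 forms the manganese enolate of the keto ester and oxidises it to the electrophilic C4 radical, which adds to C5 (ring A, 6-endo-trig, tertiary C10 radical) and then from C10 to C9 (ring B, 6-endo-trig, tertiary C8 radical); Cu(OAc)2 captures the C8 radical and the organocopper species loses a β-hydrogen from the C17 methyl to give the exocyclic alkene, the copper being returned to the divalent state by trivalent manganese. The closest known reaction type is the Mn(OAc)3/Cu(OAc)2 oxidative radical polycyclisation of unsaturated 2-methyl-3-oxo esters, including its version with 8-phenylmenthyl esters as the controlling group. C5, C10 and C9 are set by chair–chair folding of the two (E)-trisubstituted alkenes: anti addition across C5=C10 gives the trans fusion (5α-H, 10β-methyl) and the C11 chain takes the equatorial position at C9. C4 is set by two elements: the ester takes the axial position cis to the C10 methyl, as is usual when such a radical closes with the ketone inside the ring, and the phenyl ring of the auxiliary stacks over one face of the radical so that C5 bonds from the open face, which fixes the sense of the whole bicycle relative to C13. The step needs facial selectivity at C4, closure of ring B before the C10 radical is oxidised, and exocyclic termination; these are secured by the auxiliary, by the fast 6-endo closure onto the electron-rich alkene, and by the preference of the copper-mediated elimination for the least substituted alkene. The tertiary C13 acetate is too poor a nucleophile to trap C8 as a cyclic ether, and both acetates are inert to the oxidants.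

Step 14
Reactants: 19 (−)-8-phenylmenthyl (13R)-13,15-diacetoxy-3-oxolabd-8(17)-en-19-oate
Product: 20 (−)-8-phenylmenthyl (13R)-13,15-diacetoxy-3β-hydroxylabd-8(17)-en-19-oate
Conditions: NaBH4, THF–MeOH, 0 °C
Reagents that add atoms: none
Why: Hydride reduction of the ring ketone, with esters and acetates untouched at 0 °C, should give mainly the equatorial 3β-alcohol by attack from the α-face away from the axial C4 ester and C10 methyl, and since C3 is deoxygenated in step 16 either epimer serves.

Step 15
Reactants: 20 (−)-8-phenylmenthyl (13R)-13,15-diacetoxy-3β-hydroxylabd-8(17)-en-19-oate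
Product: 21 (−)-8-phenylmenthyl (13R)-13,15-diacetoxy-3β-[(imidazol-1-yl)thiocarbonyloxy]labd-8(17)-en-19-oate
Conditions: 1,1'-thiocarbonyldiimidazole, DMAP (cat.), ClCH2CH2Cl, reflux
Reagents that add atoms: 1,1'-thiocarbonyldiimidazole, S=C(n1ccnc1)n1ccnc1
Why: Thioacylation of the secondary alcohol (first stage of the Barton–McCombie deoxygenation) runs under neutral conditions that the acetates and the hindered ester tolerate.

Step 16
Reactants: 21 (−)-8-phenylmenthyl (13R)-13,15-diacetoxy-3β-[(imidazol-1-yl)thiocarbonyloxy]labd-8(17)-en-19-oate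
Product: 22 (−)-8-phenylmenthyl (13R)-13,15-diacetoxylabd-8(17)-en-19-oate
Conditions: Bu3SnH, AIBN (cat.), toluene, reflux
Reagents that add atoms: none
Why: Barton–McCombie radical deoxygenation: the stannyl radical adds to sulfur, the C3–O bond fragments, and the secondary C3 radical takes hydrogen from Bu3SnH, the C8=C17 alkene being out of reach for cyclisation.

Step 17
Reactants: 22 (−)-8-phenylmenthyl (13R)-13,15-diacetoxylabd-8(17)-en-19-oate
Product: 23 (13R)-labd-8(17)-ene-13,15,19-triol
Conditions: LiAlH4, THF, reflux; aqueous NaOH work-up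
Reagents that add atoms: none
Why: LiAlH4 reduces the hindered axial ester to the C19 alcohol with release of the recoverable auxiliary and cleaves both acetates, without touching any stereocentre or the alkene.

Step 18
Reactants: 23 (13R)-labd-8(17)-ene-13,15,19-triol
Product: 24 (13R)-13-hydroxylabd-8(17)-ene-15,19-dial
Conditions: TEMPO (cat.), PhI(OAc)2, CH2Cl2, rt
Reagents that add atoms: none
Why: Oxoammonium (TEMPO) oxidation with PhI(OAc)2 as the terminal oxidant converts both primary alcohols to aldehydes and cannot oxidise the tertiary C13 alcohol or the alkene.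

Step 19
Reactants: 24 (13R)-13-hydroxylabd-8(17)-ene-15,19-dial
Product: 25 (13R)-13-hydroxylabd-8(17)-ene-15,19-dioic acid (target)
Conditions: NaClO2, NaH2PO4, 2-methyl-2-butene, t-BuOH–H2O, rt
Reagents that add atoms: sodium chlorite, [Na+].[O-]Cl=O
Why: Pinnick oxidation converts both aldehydes to acids under buffered conditions that avoid dehydration of the β-hydroxy aldehyde, and 2-methyl-2-butene scavenges HOCl so that the exocyclic alkene is spared.

**Compound list**

1 | (R)-(−)-linalool, (3R)-3,7-dimethylocta-1,6-dien-3-ol | CC(C)=CCC[C@@](C)(O)C=C | starting material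
2 | (2E,6R)-2,6-dimethylocta-2,7-diene-1,6-diol | OC/C(C)=C/CC[C@@](C)(O)C=C | intermediate
3 | (3R,6E)-8-bromo-3,7-dimethylocta-1,6-dien-3-ol | BrC/C(C)=C/CC[C@@](C)(O)C=C | intermediate
4 | geranyl bromide, (2E)-1-bromo-3,7-dimethylocta-2,6-diene | CC(C)=CCC/C(C)=C/CBr | starting material
5 | geranyl phenyl sulfone | CC(C)=CCC/C(C)=C/CS(=O)(=O)c1ccccc1 | intermediate
6 | 6,7-epoxygeranyl phenyl sulfone (racemic epoxide) | CC1(C)OC1CC/C(C)=C/CS(=O)(=O)c1ccccc1 | intermediate
7 | α-lithio derivative of 6 | [Li]C(/C=C(C)/CCC1OC1(C)C)S(=O)(=O)c1ccccc1 | intermediate (not isolated)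
8 | (3R,6E,10E)-14,15-epoxy-3,7,11,15-tetramethyl-9-(phenylsulfonyl)hexadeca-1,6,10-trien-3-ol (mixture at C9 and C14) | CC1(C)OC1CC/C(C)=C/C(C/C(C)=C/CC[C@@](C)(O)C=C)S(=O)(=O)c1ccccc1 | intermediate
9 | (3R,6E,10E)-14,15-epoxy-3,7,11,15-tetramethylhexadeca-1,6,10-trien-3-ol (C14 epimers) | CC1(C)OC1CC/C(C)=C/CC/C(C)=C/CC[C@@](C)(O)C=C | intermediate
10 | B-alkyl-9-BBN adduct of 9 (boron on C1) | CC1(C)OC1CC/C(C)=C/CC/C(C)=C/CC[C@@](C)(O)CCB1C2CCCC1CCC2 | intermediate (not isolated)
11 | (3R,6E,10E)-14,15-epoxy-3,7,11,15-tetramethylhexadeca-6,10-diene-1,3-diol | CC1(C)OC1CC/C(C)=C/CC/C(C)=C/CC[C@@](C)(O)CCO | intermediate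
12 | (3R,6E,10E)-14,15-epoxy-3,7,11,15-tetramethylhexadeca-6,10-diene-1,3-diyl diacetate | CC1(C)OC1CC/C(C)=C/CC/C(C)=C/CC[C@@](C)(OC(C)=O)CCOC(C)=O | intermediate
13 | (3R,6E,10E)-3,7,11-trimethyl-14-oxotetradeca-6,10-diene-1,3-diyl diacetate | O=CCC/C(C)=C/CC/C(C)=C/CC[C@@](C)(OC(C)=O)CCOC(C)=O | intermediate
14 | (−)-8-phenylmenthol, (1R,2S,5R)-5-methyl-2-(2-phenylpropan-2-yl)cyclohexan-1-ol | O[C@@H]1C[C@H](C)CC[C@H]1C(C)(C)c1ccccc1 | starting material
15 | ethyl 2-methyl-3-oxobutanoate | CCOC(=O)C(C)C(C)=O | starting material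
16 | (−)-8-phenylmenthyl 2-methyl-3-oxobutanoate (C2 epimers) | CC(=O)C(C)C(=O)O[C@@H]1C[C@H](C)CC[C@H]1C(C)(C)c1ccccc1 | intermediate
17 | (−)-8-phenylmenthyl 2-diazopropanoate | CC(=[N+]=[N-])C(=O)O[C@@H]1C[C@H](C)CC[C@H]1C(C)(C)c1ccccc1 | intermediate
18 | (−)-8-phenylmenthyl (6E,10E,14R)-14,16-diacetoxy-2,6,10,14-tetramethyl-3-oxohexadeca-6,10-dienoate (C2 epimers) | CC(C(=O)O[C@@H]1C[C@H](C)CC[C@H]1C(C)(C)c1ccccc1)C(=O)CC/C(C)=C/CC/C(C)=C/CC[C@@](C)(OC(C)=O)CCOC(C)=O | intermediate
19 | (−)-8-phenylmenthyl (13R)-13,15-diacetoxy-3-oxolabd-8(17)-en-19-oate | C=C1CC[C@@H]2[C@](C)(CCC(=O)[C@]2(C)C(=O)O[C@@H]3C[C@H](C)CC[C@H]3C(C)(C)c3ccccc3)[C@H]1CC[C@@](C)(OC(C)=O)CCOC(C)=O | intermediate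
20 | (−)-8-phenylmenthyl (13R)-13,15-diacetoxy-3β-hydroxylabd-8(17)-en-19-oate | C=C1CC[C@@H]2[C@](C)(CC[C@H](O)[C@]2(C)C(=O)O[C@@H]3C[C@H](C)CC[C@H]3C(C)(C)c3ccccc3)[C@H]1CC[C@@](C)(OC(C)=O)CCOC(C)=O | intermediate
21 | (−)-8-phenylmenthyl (13R)-13,15-diacetoxy-3β-[(imidazol-1-yl)thiocarbonyloxy]labd-8(17)-en-19-oate | C=C1CC[C@@H]2[C@](C)(CC[C@H](OC(=S)n4ccnc4)[C@]2(C)C(=O)O[C@@H]3C[C@H](C)CC[C@H]3C(C)(C)c3ccccc3)[C@H]1CC[C@@](C)(OC(C)=O)CCOC(C)=O | intermediate
22 | (−)-8-phenylmenthyl (13R)-13,15-diacetoxylabd-8(17)-en-19-oate | C=C1CC[C@@H]2[C@](C)(CCC[C@]2(C)C(=O)O[C@@H]3C[C@H](C)CC[C@H]3C(C)(C)c3ccccc3)[C@H]1CC[C@@](C)(OC(C)=O)CCOC(C)=O | intermediate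
23 | (13R)-labd-8(17)-ene-13,15,19-triol | C=C1CC[C@@H]2[C@](C)(CCC[C@]2(C)CO)[C@H]1CC[C@@](C)(O)CCO | intermediate
24 | (13R)-13-hydroxylabd-8(17)-ene-15,19-dial | C=C1CC[C@@H]2[C@](C)(CCC[C@]2(C)C=O)[C@H]1CC[C@@](C)(O)CC=O | intermediate
25 | (13R)-13-hydroxylabd-8(17)-ene-15,19-dioic acid | C=C1CC[C@@H]2[C@](C)(CCC[C@]2(C)C(=O)O)[C@H]1CC[C@@](C)(O)CC(=O)O | target

**Step count and risks**

Total step count: 19. Longest linear sequence: 15 steps (steps 1, 2, 5, 6, 7, 8, 9, 12, 13, 14, 15, 16, 17, 18, 19, from (R)-linalool).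

Steps most likely to fail:

Step 13. The facial selectivity at the C4 radical may be low or of the wrong sense, and ring A closure may be slowed by forming the quaternary C4 in the radical step. The fallback takes the C4 methyl out of the radical step and uses chelation control. It sets out from aldehyde 13. Roskamp homologation with ethyl diazoacetate (SnCl2, CH2Cl2) would give ethyl keto ester F1. DMAP-catalysed transesterification with (+)-8-phenylmenthol, the antipode of 14, would give 2-unsubstituted keto ester F2. The antipode is chosen because the chelated enolate closes with the ester equatorial, which reverses the relation between the shielded face and the sense of the bicycle. Cyclisation of F2 with Mn(OAc)3·2H2O and Cu(OAc)2·H2O in the presence of Yb(OTf)3 in CF3CH2OH would give bicyclic keto ester F3. C-Methylation (K2CO3, MeI, acetone) from the α-face, anti to the C10 methyl, would set C4 and give methylated keto ester F4. The conditions of steps 14 to 16 would then give alcohol F5, imidazolide F6 and deoxygenated ester F7, and LiAlH4 brings the route back at triol 23.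

Step 6. The epoxide may be opened by LiBHEt3 in competition with desulfonylation, or the allyl unit may be reduced with transposition. The fallback introduces the epoxide only after the hydride step. It sets out from bromide 3 and sulfone 5. Deprotonation of 5 with n-BuLi would give lithio sulfone F8, and alkylation with 3 would give coupled sulfone F9. PdCl2(dppp)/LiBHEt3 would give (R)-geranyllinalool F10. NBS in aqueous THF at 0 °C, which prefers the terminal trisubstituted alkene of an extended polyprenyl chain, would give bromohydrin F11, and K2CO3 in MeOH closes it to epoxide 9, where the route is rejoined.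

Step 12. The hindered 2-substituted diazo ester may add slowly, alkyl migration may compete with hydride shift, or the Lewis acid may attack the diene. The fallback is a two-step Reformatsky addition and oxidation. It sets out from alcohol 14, which with 2-bromopropanoyl bromide and pyridine would give bromo ester F12. Its zinc enolate (Zn, THF) would add to aldehyde 13 to give hydroxy ester F13, and Dess–Martin oxidation returns to keto ester 18.

Further compounds
F1 | step 13 | ethyl (6E,10E,14R)-14,16-diacetoxy-6,10,14-trimethyl-3-oxohexadeca-6,10-dienoate | CCOC(=O)CC(=O)CC/C(C)=C/CC/C(C)=C/CC[C@@](C)(OC(C)=O)CCOC(C)=O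
F2 | step 13 | (+)-8-phenylmenthyl (6E,10E,14R)-14,16-diacetoxy-6,10,14-trimethyl-3-oxohexadeca-6,10-dienoate | O=C(CC(=O)CC/C(C)=C/CC/C(C)=C/CC[C@@](C)(OC(C)=O)CCOC(C)=O)O[C@H]1C[C@@H](C)CC[C@@H]1C(C)(C)c1ccccc1
F3 | step 13 | (+)-8-phenylmenthyl (13R)-13,15-diacetoxy-3-oxo-18-norlabd-8(17)-en-19-oate (C4 enolisable) | C=C1CC[C@@H]2[C@](C)(CCC(=O)C2C(=O)O[C@H]3C[C@@H](C)CC[C@@H]3C(C)(C)c3ccccc3)[C@H]1CC[C@@](C)(OC(C)=O)CCOC(C)=O
F4 | step 13 | (+)-8-phenylmenthyl (13R)-13,15-diacetoxy-3-oxolabd-8(17)-en-19-oate | C=C1CC[C@@H]2[C@](C)(CCC(=O)[C@]2(C)C(=O)O[C@H]3C[C@@H](C)CC[C@@H]3C(C)(C)c3ccccc3)[C@H]1CC[C@@](C)(OC(C)=O)CCOC(C)=O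
F5 | step 13 | (+)-8-phenylmenthyl (13R)-13,15-diacetoxy-3β-hydroxylabd-8(17)-en-19-oate | C=C1CC[C@@H]2[C@](C)(CC[C@H](O)[C@]2(C)C(=O)O[C@H]3C[C@@H](C)CC[C@@H]3C(C)(C)c3ccccc3)[C@H]1CC[C@@](C)(OC(C)=O)CCOC(C)=O
F6 | step 13 | (+)-8-phenylmenthyl (13R)-13,15-diacetoxy-3β-[(imidazol-1-yl)thiocarbonyloxy]labd-8(17)-en-19-oate | C=C1CC[C@@H]2[C@](C)(CC[C@H](OC(=S)n4ccnc4)[C@]2(C)C(=O)O[C@H]3C[C@@H](C)CC[C@@H]3C(C)(C)c3ccccc3)[C@H]1CC[C@@](C)(OC(C)=O)CCOC(C)=O
F7 | step 13 | (+)-8-phenylmenthyl (13R)-13,15-diacetoxylabd-8(17)-en-19-oate | C=C1CC[C@@H]2[C@](C)(CCC[C@]2(C)C(=O)O[C@H]3C[C@@H](C)CC[C@@H]3C(C)(C)c3ccccc3)[C@H]1CC[C@@](C)(OC(C)=O)CCOC(C)=O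
F8 | step 6 | α-lithio geranyl phenyl sulfone | [Li]C(/C=C(C)/CCC=C(C)C)S(=O)(=O)c1ccccc1
F9 | step 6 | (3R,6E,10E)-3,7,11,15-tetramethyl-9-(phenylsulfonyl)hexadeca-1,6,10,14-tetraen-3-ol (C9 epimers) | CC(C)=CCC/C(C)=C/C(C/C(C)=C/CC[C@@](C)(O)C=C)S(=O)(=O)c1ccccc1
F10 | step 6 | (R)-geranyllinalool, (3R,6E,10E)-3,7,11,15-tetramethylhexadeca-1,6,10,14-tetraen-3-ol | CC(C)=CCC/C(C)=C/CC/C(C)=C/CC[C@@](C)(O)C=C
F11 | step 6 | (3R,6E,10E)-14-bromo-3,7,11,15-tetramethylhexadeca-1,6,10-triene-3,15-diol (C14 epimers) | CC(C)(O)C(Br)CC/C(C)=C/CC/C(C)=C/CC[C@@](C)(O)C=C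
F12 | step 12 | (−)-8-phenylmenthyl 2-bromopropanoate (C2 epimers) | CC(Br)C(=O)O[C@@H]1C[C@H](C)CC[C@H]1C(C)(C)c1ccccc1
F13 | step 12 | (−)-8-phenylmenthyl (6E,10E,14R)-14,16-diacetoxy-3-hydroxy-2,6,10,14-tetramethylhexadeca-6,10-dienoate (C2 and C3 epimers) | CC(C(=O)O[C@@H]1C[C@H](C)CC[C@H]1C(C)(C)c1ccccc1)C(O)CC/C(C)=C/CC/C(C)=C/CC[C@@](C)(OC(C)=O)CCOC(C)=O
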